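**Retrosynthetic overview**

- The target is one six-membered carbocycle with no stereocentre. Its C1 carbonyl sits between OMe on C2 and the heptadecyl chain on C6, and the second carbonyl is at C4. The route rests on this contiguous C6-alkyl / C1-oxygen / C2-methoxy triad.
- The C4 carbonyl is disconnected last: para-oxygenation of 2-heptadecyl-6-methoxyphenol.
- The phenol is cut at C6–C1′ and at C1–O, across what was the strained C1–C6 bond of 3-methoxybenzyne. Heptadecyllithium is the carbon nucleophile at C6; borate followed by peroxide is the oxygen electrophile at C1.
- The aryne comes from 3-fluoroanisole by lithiation between F and OMe and loss of LiF. Heptadecyllithium comes from 1-bromoheptadecane and lithium metal.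
- No ring is formed at any stage: the benzene ring of 3-fluoroanisole is carried through and becomes the quinone ring.

Key step: step 2

Remark: the target is achiral, so no stereocontrol is needed. Heptadecyllithium is handled as a filtered, titrated ethereal solution and is counted as an intermediate.

**Route**

Step 1
Reactants: 1 1-bromoheptadecane
Product: 2 heptadecyllithium (solution in Et2O, filtered under argon and titrated)
Conditions: Li metal (1% Na, 2.5 equiv), Et2O, −10 → 0 °C, Ar, slow addition of 1
Reagents that add atoms: lithium metal [Li]
Why: Direct reductive lithiation of a primary alkyl bromide at the lithium surface is the classical preparation of primary alkyllithiums; the sodium content initiates the insertion, and slow addition at low temperature should keep Wurtz coupling to the inert C34 alkane minor.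

Step 2
Reactants: 3 3-fluoroanisole; 2 heptadecyllithium; 4 hydrogen peroxide
Product: 9 2-heptadecyl-6-methoxyphenol, via 2-fluoro-6-methoxyphenyllithium 5 (not isolated), via 3-methoxybenzyne 6 (not isolated), via 2-heptadecyl-6-methoxyphenyllithium 7 (not isolated), via lithium (2-heptadecyl-6-methoxyphenyl)trimethoxyborate 8 (not isolated)
Conditions: s-BuLi (1.0 equiv), THF, −78 °C, 1 h; 2 (1.5 equiv, Et2O), −78 → −10 °C; B(OMe)3 (3 equiv), −78 °C → rt; AcOH, 30% aq H2O2, 0 °C → rt
Reagents that add atoms: trimethyl borate COB(OC)OC (its boron and methoxy groups are carried only in intermediate 8 and are removed on oxidation; the phenol oxygen of 9 comes from reactant 4)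
Why: s-BuLi removes the hydrogen flanked by F and OMe (directed ortho-metalation) to give 5, which on warming loses LiF to form aryne 6; heptadecyllithium carbolithiates the strained bond to give 7, B(OMe)3 captures 7 as ate complex 8, and peroxide induces the 1,2-aryl shift from boron to oxygen, with hydrolysis releasing phenol 9. The closest known reaction type is the tandem addition of an organolithium to a haloarene-derived aryne with electrophilic quench of the resulting ortho-lithio species, joined to the standard aryllithium–borate–peroxide hydroxylation. No ring is closed and no stereocentre is created. The step needs regioselective attack of the carbon nucleophile at the aryne carbon remote from OMe: the sigma-withdrawing methoxy group distorts the aryne so that the distal carbon is the more electrophilic one, and the carbanion develops next to oxygen, where induction and lithium–oxygen coordination stabilise it. It also needs the aryne to be intercepted by 2 and not by aryllithiums 5 or 7, which an excess of the more nucleophilic primary alkyllithium, full consumption of s-BuLi before warming, and slow warming that keeps the aryne concentration low should secure. Because the boron-to-oxygen migration occurs at the carbon that carried lithium, the oxygen is placed exactly between the chain and the methoxy group.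

Step 3
Reactants: 9 2-heptadecyl-6-methoxyphenol
Product: 10 2-heptadecyl-6-methoxy-1,4-benzoquinone (2-heptadecyl-6-methoxycyclohexa-2,5-diene-1,4-dione), the target
Conditions: O2 (1 atm), Co(salen) (divalent cobalt complex of N,N′-bis(salicylidene)ethylenediamine, C16H14CoN2O2; 10 mol %), amine-free DMF/CH2Cl2, rt
Reagents that add atoms: dioxygen O=O
Why: Cobalt–salen-catalysed aerobic oxidation of a 2,6-disubstituted phenol to the para-benzoquinone (salcomine oxidation) should work because the cobalt superoxo species abstracts the phenolic hydrogen and the phenoxyl radical is oxygenated at the only unhindered position, the free para carbon, both ortho positions being blocked by the chain and OMe.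

**Compound list**

1 | 1-bromoheptadecane | CCCCCCCCCCCCCCCCCBr | starting material
2 | heptadecyllithium | [Li]CCCCCCCCCCCCCCCCC | intermediate
3 | 3-fluoroanisole (1-fluoro-3-methoxybenzene) | COc1cccc(F)c1 | starting material
4 | hydrogen peroxide | OO | starting material
5 | 2-fluoro-6-methoxyphenyllithium | COc1cccc(F)c1[Li] | intermediate
6 | 3-methoxybenzyne | COC1=CC=CC#C1 | intermediate
7 | 2-heptadecyl-6-methoxyphenyllithium | CCCCCCCCCCCCCCCCCc1cccc(OC)c1[Li] | intermediate
8 | lithium (2-heptadecyl-6-methoxyphenyl)trimethoxyborate | [Li+].CCCCCCCCCCCCCCCCCc1cccc(OC)c1[B-](OC)(OC)OC | intermediate
9 | 2-heptadecyl-6-methoxyphenol | CCCCCCCCCCCCCCCCCc1cccc(OC)c1O | intermediate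
10 | 2-heptadecyl-6-methoxy-1,4-benzoquinone | CCCCCCCCCCCCCCCCCC1=CC(=O)C=C(OC)C1=O | target

**Step count**

Total steps: 3. Longest linear sequence: 3 steps (1 → 2 → 9 → 10).

**Steps most likely to fail, with fallbacks**

Step 2. The aryne may be consumed by aryllithiums 5 or 7 instead of by 2, giving oligoaryls. Unreacted s-BuLi may add in place of the C17 chain. Aryllithium 7 may be protonated before boron capture. The fallback replaces aryne difunctionalisation by directed ortho-metalation and alkylation. It sets out from 1 and commercial guaiacol (2-methoxyphenol, COc1ccccc1O). MOMCl and i-Pr2NEt in CH2Cl2 should give 1-methoxy-2-(methoxymethoxy)benzene F1. n-BuLi/TMEDA in THF at 0 °C should metalate next to the acetal oxygen to give [3-methoxy-2-(methoxymethoxy)phenyl]lithium F2. This is alkylated in the same flask with bromide 1 to give 1-heptadecyl-3-methoxy-2-(methoxymethoxy)benzene F3. HCl in MeOH at 50 °C should cleave the acetal, and the route is rejoined at 9.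

Step 1. Wurtz homocoupling at the metal surface and sluggish initiation may give a low or irreproducible titre. The fallback changes from reductive metalation to halogen–lithium exchange. It sets out from 1. NaI in refluxing acetone (Finkelstein reaction) should give 1-iodoheptadecane F4. Treatment with t-BuLi (2.1 equiv) in pentane/Et2O at −78 °C should then deliver heptadecyllithium by iodine–lithium exchange, and the route is rejoined at 2.

Step 3. The phenoxyl radical may couple carbon-to-carbon at the para position, or oxygenation may stall through poor solubility or catalyst deactivation. The fallback installs the C4 oxygen by formylation and oxidative deformylation. It sets out from 9. Duff formylation (hexamethylenetetramine, TFA, reflux, then aqueous acid) at the only free position para to OH should give 3-heptadecyl-4-hydroxy-5-methoxybenzaldehyde F5. Dakin oxidation (4, NaOH, THF/H2O, 0 °C, argon, then acidification) should give 2-heptadecyl-6-methoxybenzene-1,4-diol F6. Oxidation with aqueous FeCl3 in EtOAc should then give the quinone, and the route is rejoined at 10.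

**Further compounds**

F1 | step 2 | 1-methoxy-2-(methoxymethoxy)benzene | COCOc1ccccc1OC
F2 | step 2 | [3-methoxy-2-(methoxymethoxy)phenyl]lithium | COCOc1c([Li])cccc1OC
F3 | step 2 | 1-heptadecyl-3-methoxy-2-(methoxymethoxy)benzene | CCCCCCCCCCCCCCCCCc1cccc(OC)c1OCOC
F4 | step 1 | 1-iodoheptadecane | CCCCCCCCCCCCCCCCCI
F5 | step 3 | 3-heptadecyl-4-hydroxy-5-methoxybenzaldehyde | CCCCCCCCCCCCCCCCCc1cc(C=O)cc(OC)c1O
F6 | step 3 | 2-heptadecyl-6-methoxybenzene-1,4-diol | CCCCCCCCCCCCCCCCCc1cc(O)cc(OC)c1O
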